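**Remark (numbering and assumptions):** labdane numbering is used for the target: ring A = C1–C5 and C10, ring B = C5–C10, C17 = exocyclic methylene carbon on C8, C18/C19 = methyl/hydroxymethyl on C4, C20 = methyl on C10, C11–C16 = side chain and lactone. Geranyl chloride, phosphonate 7, ester 20 and oxazolidinone 22 are assumed to be commercial.

## Retrosynthetic overview

1. The lactone ring is formed last, by acetonide removal and acyl transfer from an Evans syn-aldol adduct. The aldol joins C12 to C13 (aldehyde 19 + imide 24) and sets C12 and C13; C14 is bought with ester 20.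
2. Rings A and B are formed together in one cationic cascade from the acyclic epoxy triene 15: first the C4–C5 bond (ring A), then the C9–C10 bond (ring B).
3. Enabling feature: the C3 carbinol sits next to the quaternary C4 (an opened trisubstituted epoxide), C5/C10 are the carbons of a former E alkene, and the exocyclic C8=C17 alkene next to C9 in ring B is the scar of an allylsilane.
4. Only the C3/C4 epoxide is set by catalysis (Katsuki–Sharpless epoxidation). C4 (by inversion), C5, C10 and C9 are relayed from it in the cascade.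
5. Precursor 15 is built linearly from geranyl chloride by propargylation, Still–Gennari olefination (Z-CH2O on C4) and carbocupration/ethylene oxide (allylsilane plus C11–C12).

Key step: step 10

## Route

Step 1
Reactants: 1 geranyl chloride [(2E)-1-chloro-3,7-dimethylocta-2,6-diene]
Product: 2 (E)-3-(5-chloro-3-methylpent-3-en-1-yl)-2,2-dimethyloxirane (racemic)
Conditions: mCPBA (1.05 equiv), NaHCO3, CH2Cl2, 0 °C
Reagents that add atoms: mCPBA (3-chloroperoxybenzoic acid), O=C(OO)c1cccc(Cl)c1
Why: Prilezhaev epoxidation should go to the electron-rich distal trisubstituted alkene because the proximal alkene is deactivated by the allylic chlorine; the new stereocentre is racemic and is destroyed in step 3.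

Step 2
Reactants: 2 (E)-3-(5-chloro-3-methylpent-3-en-1-yl)-2,2-dimethyloxirane; 3 1-(trimethylsilyl)propyne
Product: 5 (E)-2,2-dimethyl-3-[3-methyl-8-(trimethylsilyl)oct-3-en-7-yn-1-yl]oxirane (racemic), via 3-(trimethylsilyl)prop-2-ynyllithium 4 (not isolated)
Conditions: 3, n-BuLi, THF, −78 °C; then 2, −78 → 0 °C
Reagents that add atoms: none
Why: SN2 alkylation of the silyl-stabilised propargyl anion at the primary allylic chloride should give the 1,5-enyne (the silyl group disfavours allenyl products), while the hindered trisubstituted epoxide and the E alkene stay untouched at low temperature.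

Step 3
Reactants: 5 (E)-2,2-dimethyl-3-[3-methyl-8-(trimethylsilyl)oct-3-en-7-yn-1-yl]oxirane
Product: 6 (4E)-4-methyl-9-(trimethylsilyl)non-4-en-8-ynal
Conditions: H5IO6, THF/Et2O, 0 °C
Reagents that add atoms: none
Why: Periodic acid opens the epoxide to the glycol and cleaves it (Malaprade cleavage) to the aldehyde, which keeps the former epoxide oxygen, and acetone; the alkene and silylalkyne are inert.

Step 4
Reactants: 6 (4E)-4-methyl-9-(trimethylsilyl)non-4-en-8-ynal; 7 ethyl 2-[bis(2,2,2-trifluoroethoxy)phosphoryl]propanoate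
Product: 9 ethyl (2Z,6E)-2,6-dimethyl-11-(trimethylsilyl)undeca-2,6-dien-10-ynoate, via potassium phosphonate carbanion 8 (not isolated)
Conditions: 7, KN(SiMe3)2, 18-crown-6, THF, −78 °C; then 6
Reagents that add atoms: none
Why: The Still–Gennari variant of the Horner–Wadsworth–Emmons reaction (fast elimination from the kinetic adduct of the electron-poor phosphonate) should give the Z trisubstituted enoate, which places the future C19 oxygen cis to the chain and so decides which C4 substituent becomes axial.

Step 5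
Reactants: 9 ethyl (2Z,6E)-2,6-dimethyl-11-(trimethylsilyl)undeca-2,6-dien-10-ynoate
Product: 10 (2Z,6E)-2,6-dimethyl-11-(trimethylsilyl)undeca-2,6-dien-10-yn-1-ol
Conditions: iBu2AlH (2.5 equiv), CH2Cl2, −78 °C; Rochelle salt work-up
Reagents that add atoms: none
Why: 1,2-Reduction of the conjugated ester by the aluminium hydride gives the allylic alcohol with the Z geometry retained, and the silylalkyne is not hydroaluminated at −78 °C.

Step 6
Reactants: 10 (2Z,6E)-2,6-dimethyl-11-(trimethylsilyl)undeca-2,6-dien-10-yn-1-ol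
Product: 11 (2Z,6E)-2,6-dimethylundeca-2,6-dien-10-yn-1-ol
Conditions: K2CO3 (0.2 equiv), MeOH, rt
Reagents that add atoms: none
Why: Base-catalysed methanolysis of the C(sp)–Si bond frees the terminal alkyne without touching the alkenes or the allylic alcohol.

Step 7
Reactants: 11 (2Z,6E)-2,6-dimethylundeca-2,6-dien-10-yn-1-ol
Product: 13 (2Z,6E,10Z)-2,6-dimethyl-10-[(trimethylsilyl)methyl]trideca-2,6,10-triene-1,13-diol, via alkenylcopper alkoxide 12 (not isolated)
Conditions: Me3SiCH2MgCl (1.0 equiv), Et2O, 0 °C (alkoxide); Me3SiCH2Cu·MgBrCl (2 equiv, from Me3SiCH2MgCl + CuBr·SMe2), Et2O/Me2S, −30 → 0 °C; then Me3SiCH2MgCl (2 equiv) and ethylene oxide (excess), −40 → 0 °C; aq NH4Cl/NH3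
Reagents that add atoms: (trimethylsilyl)methylmagnesium chloride, C[Si](C)(C)C[Mg]Cl; ethylene oxide, C1CO1
Why: Normant carbocupration adds the silylmethyl group (to the internal carbon) and copper syn across the terminal alkyne, and the alkenyl–copper bond is then replaced with retention by ethylene oxide with the silylmethyl group on copper as the non-transferred ligand, so CH2SiMe3 and the hydroxyethyl chain end up cis, the geometry that later makes the C9 side chain equatorial.

Step 8
Reactants: 13 (2Z,6E,10Z)-2,6-dimethyl-10-[(trimethylsilyl)methyl]trideca-2,6,10-triene-1,13-diol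
Product: 14 (3Z,7E)-10-[(2R,3S)-3-(hydroxymethyl)-3-methyloxiran-2-yl]-8-methyl-4-[(trimethylsilyl)methyl]deca-3,7-dien-1-ol
Conditions: Ti(OiPr)4 (0.2 equiv), L-(+)-diethyl tartrate (0.24 equiv), t-BuOOH, 4 Å molecular sieves, CH2Cl2, −20 °C
Reagents that add atoms: tert-butyl hydroperoxide, CC(C)(C)OO
Why: Katsuki–Sharpless asymmetric epoxidation is selective for the allylic alcohol (the homoallylic alcohol and the isolated alkenes react far more slowly), and with the L-(+)-tartrate the oxygen is delivered to the face that gives the (2S,3R)-2-methyl-2,3-epoxy alcohol, which fixes C3 and the configuration from which C4 is later inverted.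

Step 9
Reactants: 14 (3Z,7E)-10-[(2R,3S)-3-(hydroxymethyl)-3-methyloxiran-2-yl]-8-methyl-4-[(trimethylsilyl)methyl]deca-3,7-dien-1-ol
Product: 15 bis(tert-butyldimethylsilyl) ether of 14 (both primary hydroxyls silylated)
Conditions: TBSCl (2.5 equiv), imidazole, DMF, 0 °C → rt
Reagents that add atoms: tert-butyldimethylsilyl chloride, CC(C)(C)[Si](C)(C)Cl
Why: Standard silylation of both primary alcohols gives ethers that cannot act as neighbouring groups toward the epoxide (unlike esters) and survive the Lewis acid of step 10.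

Step 10
Reactants: 15 bis(tert-butyldimethylsilyl) ether of 14
Product: 16 (1R,2R,4aS,5R,8aS)-1-({[tert-butyl(dimethyl)silyl]oxy}methyl)-5-(2-{[tert-butyl(dimethyl)silyl]oxy}ethyl)-1,4a-dimethyl-6-methylidenedecahydronaphthalen-2-ol
Conditions: MeAlCl2 (2.0 equiv), CH2Cl2, −78 °C; then Et3N, MeOH/H2O
Reagents that add atoms: none
Why: MeAlCl2 coordinates the epoxide oxygen, the C4–O bond ionises at the tertiary carbon while the E C5=C10 alkene attacks C4 anti to the leaving oxygen (C4–C5 bond, ring A), the C10 cation is captured by the allylsilane carbon C9 (C9–C10 bond, ring B), and the β-silyl cation at C8 loses the silyl group to leave only the exocyclic C8=C17 alkene; the closest known reaction type is the Lewis-acid epoxide-initiated cation–olefin polycyclisation with a Hosomi–Sakurai-type allylsilane terminator. Ring A closes in a 6-endo mode (endo opening of the epoxide at C4, 6-endo-trig on C5=C10) and ring B 6-endo-trig on C8=C9, both through chair-like transition states. C3 keeps the configuration set in step 8 and its oxygen becomes the equatorial hydroxyl; C4 is formed with inversion, so the Z-placed CH2OTBS group becomes axial and cis to the C3 oxygen and the methyl equatorial. C5 and C10 arise by anti addition across the E alkene (trans ring fusion, C10 methyl axial on the face of the CH2OTBS group), and C9 follows from the allylsilane geometry, whose chain trans to C7 becomes the equatorial side chain. The step needs opening at C4 and not C3, a chair–chair fold and elimination to the exocyclic alkene only; the cation-stabilising tertiary C4, the non-participating silyl ether, the defined alkene geometries and the CH2SiMe3 group secure these. MeAlCl2 also removes adventitious acid as methane, which protects the allylsilane from protodesilylation.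

Step 11
Reactants: 16 (1R,2R,4aS,5R,8aS)-1-({[tert-butyl(dimethyl)silyl]oxy}methyl)-5-(2-{[tert-butyl(dimethyl)silyl]oxy}ethyl)-1,4a-dimethyl-6-methylidenedecahydronaphthalen-2-ol
Product: 17 (1R,2R,4aS,5R,8aS)-5-(2-hydroxyethyl)-1-(hydroxymethyl)-1,4a-dimethyl-6-methylidenedecahydronaphthalen-2-ol
Conditions: Bu4NF (3 equiv), THF, rt → 40 °C
Reagents that add atoms: none
Why: Fluoride cleaves both Si–O bonds (the hindered axial C19 ether may need gentle warming) and nothing else in the molecule is fluoride-sensitive once the allylsilane is gone.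

Step 12
Reactants: 17 (1R,2R,4aS,5R,8aS)-5-(2-hydroxyethyl)-1-(hydroxymethyl)-1,4a-dimethyl-6-methylidenedecahydronaphthalen-2-ol
Product: 18 3,19-O-isopropylidene acetal of 17 (1,3-dioxane across the C3 hydroxyl and the C19 hydroxymethyl; C12 hydroxyl free)
Conditions: Me2C(OMe)2 (1.5 equiv), PPTS (cat.), CH2Cl2, rt
Reagents that add atoms: 2,2-dimethoxypropane, COC(C)(C)OC
Why: Acid-catalysed transketalisation should select the cis 1,3-diol (equatorial C3 hydroxyl, axial C19 hydroxymethyl), which closes a six-membered dioxane, and leave the isolated primary C12 alcohol free.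

Step 13
Reactants: 18 3,19-O-isopropylidene acetal of 17
Product: 19 2-[3,19-O-isopropylidene-protected decalinyl]acetaldehyde (the C12 aldehyde of 18)
Conditions: Dess–Martin periodinane, NaHCO3, CH2Cl2, 0 °C → rt
Reagents that add atoms: none
Why: Buffered Dess–Martin oxidation converts the primary alcohol to the aldehyde without acid that could cleave the acetonide or move the exocyclic alkene; C9 is not α to the carbonyl, so no stereocentre is at risk.

Step 14
Reactants: 20 methyl 2-[(4S)-2,2-dimethyl-1,3-dioxolan-4-yl]acetate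
Product: 21 2-[(4S)-2,2-dimethyl-1,3-dioxolan-4-yl]acetic acid
Conditions: LiOH, THF/H2O, 0 °C; then 1 M HCl to pH 4 at 0 °C
Reagents that add atoms: lithium hydroxide, [Li+].[OH-]
Why: Saponification of the methyl ester under cold basic conditions leaves the acetonide and the C14 stereocentre intact, and the acid is used at once.

Step 15
Reactants: 21 2-[(4S)-2,2-dimethyl-1,3-dioxolan-4-yl]acetic acid; 22 (S)-4-benzyl-1,3-oxazolidin-2-one
Product: 24 (4S)-4-benzyl-3-{2-[(4S)-2,2-dimethyl-1,3-dioxolan-4-yl]acetyl}-1,3-oxazolidin-2-one, via mixed pivalic anhydride 23 (not isolated)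
Conditions: t-BuCOCl, Et3N, THF, −20 °C; then 22, LiCl, rt
Reagents that add atoms: none
Why: N-Acylation of the oxazolidinone by the mixed anhydride under LiCl/Et3N activation occurs at the less hindered carbonyl and avoids strong base, so the β-alkoxy acid is not eliminated.

Step 16
Reactants: 19 2-[3,19-O-isopropylidene-protected decalinyl]acetaldehyde; 24 (4S)-4-benzyl-3-{2-[(4S)-2,2-dimethyl-1,3-dioxolan-4-yl]acetyl}-1,3-oxazolidin-2-one
Product: 26 (4S)-4-benzyl-3-[(2R,3R)-2-[(4S)-2,2-dimethyl-1,3-dioxolan-4-yl]-3-hydroxy-4-(3,19-O-isopropylidene-protected decalinyl)butanoyl]-1,3-oxazolidin-2-one, via dibutylboron enolate 25 (not isolated)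
Conditions: 24 (1.3 equiv), Bu2BOTf, iPr2NEt, CH2Cl2, −78 → 0 °C; then 19, −78 → 0 °C; pH 7 buffer, MeOH, H2O2, 0 °C
Reagents that add atoms: none
Why: In the Evans syn aldol the Z boron enolate reacts through a closed chair (Zimmerman–Traxler) transition state with the benzyl group shielding one enolate face, which should set C12 (R) and C13 (R) together under auxiliary control, while the covalent boron enolate resists β-elimination of the dioxolane oxygen.

Step 17
Reactants: 26 (4S)-4-benzyl-3-[(2R,3R)-2-[(4S)-2,2-dimethyl-1,3-dioxolan-4-yl]-3-hydroxy-4-(3,19-O-isopropylidene-protected decalinyl)butanoyl]-1,3-oxazolidin-2-one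
Product: 28 the target (3R,4S)-4-hydroxy-3-{(1R)-1-hydroxy-2-[(1R,4aS,5R,6R,8aS)-6-hydroxy-5-(hydroxymethyl)-5,8a-dimethyl-2-methylidenedecahydronaphthalen-1-yl]ethyl}oxolan-2-one, via tetraol imide 27 (not isolated)
Conditions: AcOH/THF/H2O (3:1:1), 40 °C
Reagents that add atoms: none
Why: Aqueous acetic acid hydrolyses both acetonides and the freed primary C15 hydroxyl should attack the activated imide carbonyl in a 5-exo-trig acyl transfer that closes the lactone and releases the oxazolidinone; no stereocentre is touched, so the C13 side chain and the C14 hydroxyl remain cis.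

## Compound list

1 | geranyl chloride, (2E)-1-chloro-3,7-dimethylocta-2,6-diene | CC(C)=CCC/C(C)=C/CCl | starting material
2 | (E)-3-(5-chloro-3-methylpent-3-en-1-yl)-2,2-dimethyloxirane (racemic) | CC1(C)OC1CC/C(C)=C/CCl | intermediate
3 | 1-(trimethylsilyl)propyne | CC#C[Si](C)(C)C | starting material
4 | 3-(trimethylsilyl)prop-2-ynyllithium | [Li]CC#C[Si](C)(C)C | intermediate
5 | (E)-2,2-dimethyl-3-[3-methyl-8-(trimethylsilyl)oct-3-en-7-yn-1-yl]oxirane (racemic) | CC1(C)OC1CC/C(C)=C/CCC#C[Si](C)(C)C | intermediate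
6 | (4E)-4-methyl-9-(trimethylsilyl)non-4-en-8-ynal | O=CCC/C(C)=C/CCC#C[Si](C)(C)C | intermediate
7 | ethyl 2-[bis(2,2,2-trifluoroethoxy)phosphoryl]propanoate | CCOC(=O)C(C)P(=O)(OCC(F)(F)F)OCC(F)(F)F | starting material
8 | potassium salt of the α-carbanion of 7 | CCOC(=O)[C-](C)P(=O)(OCC(F)(F)F)OCC(F)(F)F.[K+] | intermediate
9 | ethyl (2Z,6E)-2,6-dimethyl-11-(trimethylsilyl)undeca-2,6-dien-10-ynoate | CCOC(=O)/C(C)=C\CC/C(C)=C/CCC#C[Si](C)(C)C | intermediate
10 | (2Z,6E)-2,6-dimethyl-11-(trimethylsilyl)undeca-2,6-dien-10-yn-1-ol | OC/C(C)=C\CC/C(C)=C/CCC#C[Si](C)(C)C | intermediate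
11 | (2Z,6E)-2,6-dimethylundeca-2,6-dien-10-yn-1-ol | OC/C(C)=C\CC/C(C)=C/CCC#C | intermediate
12 | alkenylcopper intermediate (chloromagnesium alkoxide; Cu cis to CH2SiMe3) | Cl[Mg]OC/C(C)=C\CC/C(C)=C/CC/C(C[Si](C)(C)C)=C/[Cu] | intermediate
13 | (2Z,6E,10Z)-2,6-dimethyl-10-[(trimethylsilyl)methyl]trideca-2,6,10-triene-1,13-diol | OC/C(C)=C\CC/C(C)=C/CC/C(C[Si](C)(C)C)=C/CCO | intermediate
14 | (3Z,7E)-10-[(2R,3S)-3-(hydroxymethyl)-3-methyloxiran-2-yl]-8-methyl-4-[(trimethylsilyl)methyl]deca-3,7-dien-1-ol | OC[C@]1(C)O[C@@H]1CC/C(C)=C/CC/C(C[Si](C)(C)C)=C/CCO | intermediate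
15 | bis(tert-butyldimethylsilyl) ether of 14 | CC(C)(C)[Si](C)(C)OC[C@]1(C)O[C@@H]1CC/C(C)=C/CC/C(C[Si](C)(C)C)=C/CCO[Si](C)(C)C(C)(C)C | intermediate
16 | (1R,2R,4aS,5R,8aS)-1-({[tert-butyl(dimethyl)silyl]oxy}methyl)-5-(2-{[tert-butyl(dimethyl)silyl]oxy}ethyl)-1,4a-dimethyl-6-methylidenedecahydronaphthalen-2-ol | C=C1CC[C@@H]2[C@](C)(CO[Si](C)(C)C(C)(C)C)[C@H](O)CC[C@@]2(C)[C@@H]1CCO[Si](C)(C)C(C)(C)C | intermediate
17 | (1R,2R,4aS,5R,8aS)-5-(2-hydroxyethyl)-1-(hydroxymethyl)-1,4a-dimethyl-6-methylidenedecahydronaphthalen-2-ol | C=C1CC[C@@H]2[C@](C)(CO)[C@H](O)CC[C@@]2(C)[C@@H]1CCO | intermediate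
18 | 3,19-O-isopropylidene acetal of 17 | C=C1CC[C@@H]2[C@]3(C)COC(C)(C)O[C@@H]3CC[C@@]2(C)[C@@H]1CCO | intermediate
19 | C12 aldehyde of 18 (decalin–CH2–CHO, acetonide retained) | C=C1CC[C@@H]2[C@]3(C)COC(C)(C)O[C@@H]3CC[C@@]2(C)[C@@H]1CC=O | intermediate
20 | methyl 2-[(4S)-2,2-dimethyl-1,3-dioxolan-4-yl]acetate | COC(=O)C[C@H]1COC(C)(C)O1 | starting material
21 | 2-[(4S)-2,2-dimethyl-1,3-dioxolan-4-yl]acetic acid | OC(=O)C[C@H]1COC(C)(C)O1 | intermediate
22 | (S)-4-benzyl-1,3-oxazolidin-2-one | O=C1N[C@@H](Cc2ccccc2)CO1 | starting material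
23 | mixed anhydride of 21 with pivalic acid | CC(C)(C)C(=O)OC(=O)C[C@H]1COC(C)(C)O1 | intermediate
24 | (4S)-4-benzyl-3-{2-[(4S)-2,2-dimethyl-1,3-dioxolan-4-yl]acetyl}-1,3-oxazolidin-2-one | O=C(C[C@H]1COC(C)(C)O1)N1[C@@H](Cc2ccccc2)COC1=O | intermediate
25 | Z dibutylboron enolate of 24 | CCCCB(CCCC)O/C(=C\[C@H]1COC(C)(C)O1)N1[C@@H](Cc2ccccc2)COC1=O | intermediate
26 | Evans syn-aldol adduct, (2R,3R)-configured acyl chain on the (S)-benzyl oxazolidinone | C=C1CC[C@@H]2[C@]3(C)COC(C)(C)O[C@@H]3CC[C@@]2(C)[C@@H]1C[C@@H](O)[C@H]([C@H]1COC(C)(C)O1)C(=O)N1[C@@H](Cc2ccccc2)COC1=O | intermediate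
27 | tetraol imide (26 without both acetonides) | C=C1CC[C@@H]2[C@](C)(CO)[C@H](O)CC[C@@]2(C)[C@@H]1C[C@@H](O)[C@H]([C@H](O)CO)C(=O)N1[C@@H](Cc2ccccc2)COC1=O | intermediate
28 | (3R,4S)-4-hydroxy-3-{(1R)-1-hydroxy-2-[(1R,4aS,5R,6R,8aS)-6-hydroxy-5-(hydroxymethyl)-5,8a-dimethyl-2-methylidenedecahydronaphthalen-1-yl]ethyl}oxolan-2-one | C=C1CC[C@@H]2[C@](C)(CO)[C@H](O)CC[C@@]2(C)[C@@H]1C[C@@H](O)[C@H]1C(=O)OC[C@H]1O | target

## Step count and risks

Total step count: 17. Longest linear sequence: 15 steps (steps 1–13, 16 and 17).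

**Step 10 (key cyclisation).** The activated epoxide may collapse before the alkene attacks (1,2-hydride shift, chloride capture), or the cascade may stop after ring A.

**Step 7 (carbocupration/ethylene oxide).** Transfer of the silylmethyl group to the unactivated alkyne may be slow, the alkyne may be deprotonated instead, or the alkenylcopper may fail to open ethylene oxide. Fallback, from 11 back to 13, building the alkene from a cyclic enol ether: double deprotonation of 11 (n-BuLi, 2 equiv) and opening of ethylene oxide (BF3·OEt2, −78 °C) would give (2Z,6E)-2,6-dimethyltrideca-2,6-dien-10-yne-1,13-diol F1. 5-Endo-dig cycloisomerisation (PdCl2(MeCN)2 cat., THF) would give (2Z,6E)-9-(4,5-dihydrofuran-2-yl)-2,6-dimethylnona-2,6-dien-1-ol F2. Nickel-catalysed Kumada-type coupling of the ring enol ether C–O bond with Me3SiCH2MgCl (NiCl2(PPh3)2 cat., reduced in the flask to zerovalent nickel, toluene, reflux) replaces that oxygen by CH2SiMe3 with retention and gives 13 with the same alkene geometry.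

**Step 17 (global deprotection and lactonisation).** Acyl transfer from the auxiliary may stay incomplete after acetonide loss, or the acid may promote dehydration of the β-hydroxy lactone. Fallback, from 26 back to 28, removing the auxiliary first: LiOH/H2O2 (THF/H2O, 0 °C) would cleave the imide to (2R,3R)-2-[(4S)-2,2-dimethyl-1,3-dioxolan-4-yl]-3-hydroxy-4-(3,19-O-isopropylidene-protected decalinyl)butanoic acid F3. Brief treatment with PPTS in MeOH/H2O at rt then removes both acetonides, and the free γ-hydroxy acid closes to lactone 28 without needing the imide as acyl donor.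

## Further compounds

F1 | step 7 | (2Z,6E)-2,6-dimethyltrideca-2,6-dien-10-yne-1,13-diol | OC/C(C)=C\CC/C(C)=C/CCC#CCCO
F2 | step 7 | (2Z,6E)-9-(4,5-dihydrofuran-2-yl)-2,6-dimethylnona-2,6-dien-1-ol | OC/C(C)=C\CC/C(C)=C/CCC1=CCCO1
F3 | step 17 | (2R,3R)-2-[(4S)-2,2-dimethyl-1,3-dioxolan-4-yl]-3-hydroxy-4-(3,19-O-isopropylidene-protected decalinyl)butanoic acid | C=C1CC[C@@H]2[C@]3(C)COC(C)(C)O[C@@H]3CC[C@@]2(C)[C@@H]1C[C@@H](O)[C@H]([C@H]1COC(C)(C)O1)C(=O)O
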